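## Retrosynthetic overview

1. Rings C and B form in one flask. Triacetic acid lactone 1 and methyl isobutyrate 2 give pyrone 3. Then 3 and prenal 4 close the pyran (ring C) to pyranopyranone 5, methoxide opens the lactone to pyran ester 6, and a Claisen closure builds the benzene ring (ring B) of chromene ketone 7. The pyrone ring of 1 is a sacrificial template: it fixes the pyran oxygen para to the acyl group and leaves C8–H free.
2. Ring A is bought as 2-methylphloroglucinol 8 and acylated with isobutyryl chloride 9 to ketone 10. It is never built, only dearomatised at the end.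
3. CH2 bridge: cut between the bridge carbon and C8 of 7. Forward, 10 and Eschenmoser's salt 11 give Mannich base 12, which loses amine to quinone methide 13 and is trapped by 7 to the achiral aromatic dimer 14.
4. First retrosynthetic cut, last forward step: the C–prenyl bond at the quaternary carbon. Pd-catalysed asymmetric dearomative prenylation of 14 with prenyl acetate 15 gives target 16 and sets its only stereocentre.
5. Ring order: C, then B (same operation); ring A is present from 8 throughout.

Assumption: the Trost ligand antipode used is the one that gives the R quaternary carbon in step 5 (an analytical run settles the choice), and 2-methylbenzene-1,3,5-triol is bought.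

## Route

Step 1
Reactants: 1 4-hydroxy-6-methyl-2H-pyran-2-one (triacetic acid lactone); 2 methyl 2-methylpropanoate (methyl isobutyrate)
Product: 3 4-hydroxy-6-(3-methyl-2-oxobutyl)-2H-pyran-2-one
Conditions: LiN(iPr)2 (3.2 equiv), THF, −78 → −20 °C; 2 (1.1 equiv), −78 → 0 °C; 1 M HCl
Reagents that add atoms: methyl 2-methylpropanoate 2, COC(=O)C(C)C
Why: Claisen-type C-acylation of the pyrone dianion at its lateral 6-methyl carbanion by the ester, the third equivalent of base holding the β-keto product as its enolate so that only one acyl group enters.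

Step 2
Reactants: 3 4-hydroxy-6-(3-methyl-2-oxobutyl)-2H-pyran-2-one; 4 3-methylbut-2-enal (prenal)
Product: 7 1-(5,7-dihydroxy-2,2-dimethyl-2H-chromen-6-yl)-2-methylpropan-1-one, via pyranopyranone 5 (not isolated), via pyran ester 6 (not isolated)
Conditions: (i) 4 (1.05 equiv), ethylenediammonium diacetate (10 mol%), 3 Å sieves, MeOH, 50 °C; (ii) Mg(OMe)2 (4 equiv, supplies the OMe of 6), MeOH, 65 °C; 1 M HCl
Reagents that add atoms: 3-methylbut-2-enal 4, CC(C)=CC=O
Why: Proposed new method: amine-catalysed Knoevenagel condensation at the enolic C3 of the 4-hydroxypyrone followed by oxa-6π electrocyclisation closes the pyran (ring C) to 5, after which Mg(OMe)2 methanolyses the now O-alkylated lactone to 6 and the 1,3-diketone carbon of 6 closes onto the ester (Claisen/Dieckmann condensation, then enolisation) to give the benzene ring (ring B) with the pyran oxygen para to the acyl group, the competing aldol mode being blocked because the ester α-carbon is fully substituted; the closest known reactions are the formal [3+3] annulation of 4-hydroxy-6-methyl-2-pyrone with enals and the methoxide-induced biomimetic recyclisation of 6-(2-oxoalkyl)pyrones to acylphloroglucinols.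

Step 3
Reactants: 8 2-methylbenzene-1,3,5-triol (2-methylphloroglucinol); 9 2-methylpropanoyl chloride (isobutyryl chloride)
Product: 10 2-methyl-1-(2,4,6-trihydroxy-3-methylphenyl)propan-1-one
Conditions: AlCl3 (3.5 equiv), PhNO2, 0 → 50 °C; ice/1 M HCl
Reagents that add atoms: 2-methylpropanoyl chloride 9, CC(C)C(Cl)=O
Why: Friedel–Crafts acylation of the electron-rich triol at one of its two equivalent free positions, with AlCl3 complexation of the product ketone suppressing a second acylation.

Step 4
Reactants: 10 2-methyl-1-(2,4,6-trihydroxy-3-methylphenyl)propan-1-one; 11 N,N-dimethylmethaniminium iodide (Eschenmoser's salt, Me2N=CH2+ I−); 7 1-(5,7-dihydroxy-2,2-dimethyl-2H-chromen-6-yl)-2-methylpropan-1-one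
Product: 14 1-[3-({5,7-dihydroxy-2,2-dimethyl-6-(2-methylpropanoyl)-2H-chromen-8-yl}methyl)-2,4,6-trihydroxy-5-methylphenyl]-2-methylpropan-1-one, via Mannich base 12 (not isolated), via quinone methide 13 (not isolated)
Conditions: (i) 11 (1.05 equiv), MeCN, 0 → 25 °C; (ii) 7 (1.1 equiv), NaOAc (2 equiv), 80 °C
Reagents that add atoms: N,N-dimethylmethaniminium iodide 11, C[N+](C)=C.[I-]
Why: Phenolic Mannich reaction at the only free ring carbon of 10, then thermal loss of dimethylamine to the ortho-quinone methide 13, which is trapped at the only free ring carbon (C8) of 7 in a Michael-type Friedel–Crafts alkylation, full conversion of 10 to 12 before 7 is added preventing homodimer formation.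

Step 5
Reactants: 14 the aromatic dimer from step 4; 15 3-methylbut-2-en-1-yl acetate (prenyl acetate)
Product: 16 (4R)-6-{[5,7-dihydroxy-2,2-dimethyl-6-(2-methylpropanoyl)-2H-chromen-8-yl]methyl}-3,5-dihydroxy-4-methyl-4-(3-methylbut-2-en-1-yl)-2-(2-methylpropanoyl)cyclohexa-2,5-dien-1-one (CNP0319758.1)
Conditions: Pd2(dba)3·CHCl3 (2.5 mol%), DACH-phenyl Trost ligand [N,N'-(trans-cyclohexane-1,2-diyl)bis(2-(diphenylphosphanyl)benzamide), 7.5 mol%, antipode giving 4R], 15 (1.1 equiv), Et3N (1 equiv), degassed CH2Cl2, 0 → 25 °C
Reagents that add atoms: 3-methylbut-2-en-1-yl acetate 15, CC(=O)OCC=C(C)C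
Why: Proposed new method: Pd-catalysed asymmetric allylic alkylation (Tsuji–Trost type) used as a dearomatisation, in which zerovalent palladium ionises the allylic acetate, the most acidic phenolate of 14 (the OH para to the acyl group of the trihydroxy ring) attacks the CH2 terminus of the π-prenyl complex through its less hindered ortho carbon (the one bearing methyl, not the arylmethyl group), O-allylation being reversible under the catalyst, and the chiral pocket of the ligand selects one enantiotopic face of the planar phenolate, which sets the quaternary R centre; the closest known reactions are the Pd-catalysed intermolecular asymmetric allylic dearomatisation of naphthols and the base-mediated dearomative prenylation of 3,5-disubstituted acylphloroglucinols.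

## Compound list

1 | 4-hydroxy-6-methyl-2H-pyran-2-one (triacetic acid lactone) | CC1=CC(O)=CC(=O)O1 | starting material
2 | methyl 2-methylpropanoate (methyl isobutyrate) | COC(=O)C(C)C | starting material
3 | 4-hydroxy-6-(3-methyl-2-oxobutyl)-2H-pyran-2-one | CC(C)C(=O)CC1=CC(O)=CC(=O)O1 | intermediate
4 | 3-methylbut-2-enal (prenal) | CC(C)=CC=O | starting material
5 | pyranopyranone, not isolated: 2,2-dimethyl-7-(3-methyl-2-oxobutyl)-2H,5H-pyrano[4,3-b]pyran-5-one | CC(C)C(=O)CC1=CC2=C(C=CC(C)(C)O2)C(=O)O1 | intermediate
6 | pyran ester, not isolated: methyl 2,2-dimethyl-6-(5-methyl-2,4-dioxohexyl)-2H-pyran-5-carboxylate | COC(=O)C1=C(CC(=O)CC(=O)C(C)C)OC(C)(C)C=C1 | intermediate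
7 | 1-(5,7-dihydroxy-2,2-dimethyl-2H-chromen-6-yl)-2-methylpropan-1-one | CC(C)C(=O)c1c(O)cc2OC(C)(C)C=Cc2c1O | intermediate
8 | 2-methylbenzene-1,3,5-triol (2-methylphloroglucinol) | Cc1c(O)cc(O)cc1O | starting material
9 | 2-methylpropanoyl chloride (isobutyryl chloride) | CC(C)C(Cl)=O | starting material
10 | 2-methyl-1-(2,4,6-trihydroxy-3-methylphenyl)propan-1-one | CC(C)C(=O)c1c(O)cc(O)c(C)c1O | intermediate
11 | N,N-dimethylmethaniminium iodide (Eschenmoser's salt) | C[N+](C)=C.[I-] | starting material
12 | Mannich base, not isolated: 1-{3-[(dimethylamino)methyl]-2,4,6-trihydroxy-5-methylphenyl}-2-methylpropan-1-one | CC(C)C(=O)c1c(O)c(C)c(O)c(CN(C)C)c1O | intermediate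
13 | quinone methide, not isolated: 3,5-dihydroxy-2-methyl-6-methylidene-4-(2-methylpropanoyl)cyclohexa-2,4-dien-1-one | CC(C)C(=O)C1=C(O)C(=C)C(=O)C(C)=C1O | intermediate
14 | 1-[3-({5,7-dihydroxy-2,2-dimethyl-6-(2-methylpropanoyl)-2H-chromen-8-yl}methyl)-2,4,6-trihydroxy-5-methylphenyl]-2-methylpropan-1-one (achiral) | CC(C)C(=O)c1c(O)c(C)c(O)c(Cc2c(O)c(C(=O)C(C)C)c(O)c3C=CC(C)(C)Oc23)c1O | intermediate
15 | 3-methylbut-2-en-1-yl acetate (prenyl acetate) | CC(=O)OCC=C(C)C | starting material
16 | (4R)-6-{[5,7-dihydroxy-2,2-dimethyl-6-(2-methylpropanoyl)-2H-chromen-8-yl]methyl}-3,5-dihydroxy-4-methyl-4-(3-methylbut-2-en-1-yl)-2-(2-methylpropanoyl)cyclohexa-2,5-dien-1-one | CC(C)=CC[C@]1(C)C(O)=C(Cc2c(O)c(C(=O)C(C)C)c(O)c3c2OC(C)(C)C=C3)C(=O)C(C(=O)C(C)C)=C1O | target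

## Step count and risks

Total step count: 5. Longest linear sequence: 4 steps (steps 1, 2, 4, 5).

The three steps most likely to fail, in order of risk:

Step 5. The risks are site selectivity among five phenols, a second allylation, and the level of enantioselection. The fallback sets out from 14 and comes back at 16. 14 is prenylated without a chiral catalyst (prenyl bromide, NaOMe, MeOH, 0 °C; classical base-mediated dearomative C-alkylation at the methyl-bearing carbon) to the racemic target F1. F1 is resolved by preparative supercritical-fluid chromatography on an amylose tris(3,5-dimethylphenylcarbamate) phase. The R enantiomer is 16; the S antipode F2 is set aside.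

Step 2. The risks are Knoevenagel condensation at the side-chain CH2 instead of C3, and a lactone that re-closes instead of undergoing the Claisen closure. The fallback sets out from 3 and comes back at 7, with the order of ring formation reversed. 3 itself is treated with Mg(OMe)2 in MeOH at 65 °C, which opens the hydroxypyrone to methyl 8-methyl-3,5,7-trioxononanoate F3 and closes it by Claisen condensation to 2-methyl-1-(2,4,6-trihydroxyphenyl)propan-1-one F4. F4 is then condensed with 4 in pyridine at 110 °C to give 7 next to the regioisomer 1-(5,7-dihydroxy-2,2-dimethyl-2H-chromen-8-yl)-2-methylpropan-1-one F5, which is removed by chromatography.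

Step 1. The risks are a poorly soluble polyanion and proton transfer from the enolisable ester. The fallback sets out from 1 and comes back at 5, with the pyran closed first on the parent lactone. 1 and 4 (ethylenediammonium diacetate, MeOH, 50 °C) give 2,2,7-trimethyl-2H,5H-pyrano[4,3-b]pyran-5-one F6. Its 7-methyl group is lithiated (LiN(iPr)2, 2.2 equiv, THF, −78 °C) and acylated with 2 to give 5, now isolated. 5 is then taken to 7 with Mg(OMe)2 as in the second half of step 2.

## Further compounds

F1 | step 5 | racemic 6-{[5,7-dihydroxy-2,2-dimethyl-6-(2-methylpropanoyl)-2H-chromen-8-yl]methyl}-3,5-dihydroxy-4-methyl-4-(3-methylbut-2-en-1-yl)-2-(2-methylpropanoyl)cyclohexa-2,5-dien-1-one | CC(C)=CCC1(C)C(O)=C(Cc2c(O)c(C(=O)C(C)C)c(O)c3c2OC(C)(C)C=C3)C(=O)C(C(=O)C(C)C)=C1O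
F2 | step 5 | (4S) antipode of 16 | CC(C)=CC[C@@]1(C)C(O)=C(Cc2c(O)c(C(=O)C(C)C)c(O)c3c2OC(C)(C)C=C3)C(=O)C(C(=O)C(C)C)=C1O
F3 | step 2 | methyl 8-methyl-3,5,7-trioxononanoate | COC(=O)CC(=O)CC(=O)CC(=O)C(C)C
F4 | step 2 | 2-methyl-1-(2,4,6-trihydroxyphenyl)propan-1-one | CC(C)C(=O)c1c(O)cc(O)cc1O
F5 | step 2 | 1-(5,7-dihydroxy-2,2-dimethyl-2H-chromen-8-yl)-2-methylpropan-1-one | CC(C)C(=O)c1c(O)cc(O)c2C=CC(C)(C)Oc12
F6 | step 1 | 2,2,7-trimethyl-2H,5H-pyrano[4,3-b]pyran-5-one | CC1=CC2=C(C=CC(C)(C)O2)C(=O)O1
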